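**Retrosynthetic overview**
- Target ⇐ Rh-catalysed hydrogenation of a C4 isopropenyl group, and before that an inverting (Mitsunobu) tigloylation of the C5 alcohol of an all-trans 3-acetoxy-5-hydroxy-4-isopropenyl-cyclohexenone.
- That cyclohexenone (the only ring) ⇐ type-I carbonyl-ene closure of the C4–C5 bond of an acyclic (Z)-4-oxo-2-enal. The aldehyde carbon (terpenoid C1, an oxidised stand-in for the allyl cation) is attacked by C6 of the distal trisubstituted olefin, the same bond and polarity as in the geranyl/neryl → p-menthane cyclisation. The C3 acetoxy centre relays to C4 and C5.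
- (Z)-Oxoenal ⇐ oxidative opening of a 2,3-disubstituted furan; the Z geometry comes from the ring.
- Furan ⇐ catalytic asymmetric isobutenylzinc addition with in-flask acetylation on 3-(tigloyloxymethyl)furfural ⇐ 3-furanmethanol (C2 lithiation/DMF, then tigloyl chloride).
- Ring order: one ring only, closed in step 5.

Assumption: (+)-DAIB delivers the alkenyl group to the Re face of the furfural (mirror image of the known Si-face sense of (−)-DAIB; otherwise the enantiomeric ligand is used); ring positions are cited in p-menthane numbering (C1 bears C7H2O, C2 = C=O, C3 = CH-OAc, C4 = CH-iPr, C5 = CH-O-tigloyl, C6 = CH=).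

**Step 1**
Reactants: 1 furan-3-ylmethanol
Product: 4 3-(hydroxymethyl)furan-2-carbaldehyde, via dilithio dianion 2 (not isolated), via lithium hemiaminal dialkoxide 3 (not isolated)
Conditions: n-BuLi (2.2 equiv), THF, −78 → 0 °C; DMF (1.5 equiv), −78 °C → rt; H2O
Reagents that add atoms: N,N-dimethylformamide, CN(C)C=O
Why: Alkoxide-directed ortho-lithiation puts lithium at the furan α-position next to the CH2OLi group (C2), and formylation with DMF gives the aldehyde on hydrolysis; no stereocentre is formed.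

**Step 2**
Reactants: 4 3-(hydroxymethyl)furan-2-carbaldehyde; 5 tigloyl chloride
Product: 6 (2-formylfuran-3-yl)methyl (E)-2-methylbut-2-enoate
Conditions: 5 (1.1 equiv), pyridine (2 equiv), DMAP (5 mol%), CH2Cl2, 0 °C
Reagents that add atoms: none
Why: DMAP-catalysed O-acylation of the primary alcohol with the acid chloride; pyridine instead of a trialkylamine avoids vinylketene formation and scrambling of the tiglate geometry.

**Step 3**
Reactants: 6 (2-formylfuran-3-yl)methyl (E)-2-methylbut-2-enoate; 7 (2-methylprop-1-en-1-yl)magnesium bromide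
Product: 10 [2-[(1R)-1-acetoxy-3-methylbut-2-en-1-yl]furan-3-yl]methyl (E)-2-methylbut-2-enoate, via bis(2-methylprop-1-enyl)zinc 8 (not isolated), via zinc alkoxide 9 (not isolated)
Conditions: 7 (2.4 equiv), ZnCl2 (1.2 equiv), THF, 0 °C; 1,4-dioxane, filter off Mg salts, switch to toluene; (+)-DAIB (5 mol%), then 6, −20 → 0 °C; Ac2O (3 equiv), rt; NaHCO3 work-up, Et3N-deactivated silica
Reagents that add atoms: acetic anhydride, CC(=O)OC(C)=O
Why: Amino-alcohol-catalysed asymmetric organozinc (alkenylzinc) addition to the aldehyde, in which the ligand–zinc chelate delivers the isobutenyl group to the Re face and so sets the single controlling stereocentre (C3, R); acetylating the zinc alkoxide in the flask means the acid-labile furyl allyl carbinol is never handled.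

**Step 4**
Reactants: 10 [2-[(1R)-1-acetoxy-3-methylbut-2-en-1-yl]furan-3-yl]methyl (E)-2-methylbut-2-enoate
Product: 11 (2Z)-2-[(2R)-2-acetoxy-4-methylpent-3-enoyl]-4-oxobut-2-en-1-yl (E)-2-methylbut-2-enoate
Conditions: NBS (1.05 equiv), NaHCO3 (2 equiv), acetone/H2O 10:1, −20 °C, dark, 30 min; cold extractive work-up, crude 11 used at once
Reagents that add atoms: water, O
Why: Oxidative furan ring opening (bromination at the free C5, water capture at C2, loss of bromide) gives the ene-dicarbonyl; the cis relation of C2 and C5 in the furan becomes the Z-olefin needed for ring closure and the acetoxy stereocentre is not touched.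

**Step 5**
Reactants: 11 (2Z)-2-[(2R)-2-acetoxy-4-methylpent-3-enoyl]-4-oxobut-2-en-1-yl (E)-2-methylbut-2-enoate
Product: 13 [(3R,4S,5R)-5-acetoxy-3-hydroxy-6-oxo-4-(prop-1-en-2-yl)cyclohex-1-en-1-yl]methyl (E)-2-methylbut-2-enoate, via aluminium alkoxide 12 (not isolated)
Conditions: Me2AlCl (1.0 M in hexanes, 2.0 equiv), CH2Cl2, −78 → −40 °C; pH 7 buffer/Rochelle salt at −40 °C
Reagents that add atoms: none
Why: Proposed new method: a Lewis-acid type-I intramolecular carbonyl-ene cyclisation (the oxo version of the terpene C1→C6 closure; closest known reactions are neral → trans-isopiperitenol and citronellal → isopulegol) in which the Z-enal carbon is attacked by C6 of the prenyl-type olefin on the face fixed by A(1,3) strain (C3–H eclipses the olefin, OAc points away from the forming bond, giving 3,4-trans) through an all-equatorial half-chair with the carbonyl oxygen gauche to the CMe2 terminus for hydrogen transfer (giving 4,5-trans), while Me2AlCl traps the product as its alkoxide with loss of methane so that no protic acid is present to dehydrate it to a phenol.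

**Step 6**
Reactants: 13 [(3R,4S,5R)-5-acetoxy-3-hydroxy-6-oxo-4-(prop-1-en-2-yl)cyclohex-1-en-1-yl]methyl (E)-2-methylbut-2-enoate; 14 tiglic acid
Product: 16 [(3S,4S,5R)-5-acetoxy-3-[(E)-2-methylbut-2-enoyloxy]-6-oxo-4-(prop-1-en-2-yl)cyclohex-1-en-1-yl]methyl (E)-2-methylbut-2-enoate, via alkoxyphosphonium tiglate 15 (not isolated)
Conditions: 14 (3 equiv), PPh3 (3 equiv), DIAD (3 equiv), toluene, 0 °C → rt
Reagents that add atoms: none
Why: Mitsunobu esterification, in which SN2 displacement of the allylic oxyphosphonium by tiglate inverts C5 to the required 4,5-cis arrangement (the menthol → neomenthyl ester type of inversion); SN2′ is blocked by the fully substituted C1 and the enone disfavours ionisation.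

**Step 7**
Reactants: 16 [(3S,4S,5R)-5-acetoxy-3-[(E)-2-methylbut-2-enoyloxy]-6-oxo-4-(prop-1-en-2-yl)cyclohex-1-en-1-yl]methyl (E)-2-methylbut-2-enoate
Product: 17 [(3S,4S,5R)-5-acetoxy-3-[(E)-2-methylbut-2-enoyloxy]-6-oxo-4-(propan-2-yl)cyclohex-1-en-1-yl]methyl (E)-2-methylbut-2-enoate (CNP0218511.1)
Conditions: H2 (1–3 atm), RhCl(PPh3)3 (10 mol%), benzene, rt
Reagents that add atoms: none
Why: Homogeneous hydrogenation with Wilkinson's catalyst reduces the 1,1-disubstituted isopropenyl olefin much faster than the trisubstituted conjugated tiglate and enone olefins (as in carvone → carvotanacetone); no stereocentre is made or disturbed.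

**Compound list**
1 | furan-3-ylmethanol | OCc1ccoc1 | starting material
2 | lithium (2-lithiofuran-3-yl)methanolate (dianion, formed in the flask) | [Li]OCc1ccoc1[Li] | intermediate
3 | dilithium alkoxide of the DMF adduct, lithium [2-[(dimethylamino)(lithiooxy)methyl]furan-3-yl]methanolate (formed in the flask) | [Li]OCc1ccoc1C(O[Li])N(C)C | intermediate
4 | 3-(hydroxymethyl)furan-2-carbaldehyde | OCc1ccoc1C=O | intermediate
5 | tigloyl chloride, (E)-2-methylbut-2-enoyl chloride | C/C=C(\C)C(Cl)=O | starting material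
6 | (2-formylfuran-3-yl)methyl (E)-2-methylbut-2-enoate | C/C=C(\C)C(=O)OCc1ccoc1C=O | intermediate
7 | (2-methylprop-1-en-1-yl)magnesium bromide | CC(C)=C[Mg]Br | starting material
8 | bis(2-methylprop-1-en-1-yl)zinc (formed in the flask) | CC(C)=C[Zn]C=C(C)C | intermediate
9 | (2-methylprop-1-enyl)zinc (R)-alkoxide of the adduct (formed in the flask) | C/C=C(\C)C(=O)OCc1ccoc1[C@H](O[Zn]C=C(C)C)C=C(C)C | intermediate
10 | [2-[(1R)-1-acetoxy-3-methylbut-2-en-1-yl]furan-3-yl]methyl (E)-2-methylbut-2-enoate | C/C=C(\C)C(=O)OCc1ccoc1[C@H](OC(C)=O)C=C(C)C | intermediate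
11 | (2Z)-2-[(2R)-2-acetoxy-4-methylpent-3-enoyl]-4-oxobut-2-en-1-yl (E)-2-methylbut-2-enoate | O=C/C=C(/COC(=O)/C(C)=C/C)C(=O)[C@H](OC(C)=O)C=C(C)C | intermediate
12 | chloro(methyl)aluminium alkoxide of 13 (formed in the flask) | C/C=C(\C)C(=O)OCC1=C[C@@H](O[Al](C)Cl)[C@H](C(C)=C)[C@@H](OC(C)=O)C1=O | intermediate
13 | [(3R,4S,5R)-5-acetoxy-3-hydroxy-6-oxo-4-(prop-1-en-2-yl)cyclohex-1-en-1-yl]methyl (E)-2-methylbut-2-enoate (3-OAc, 4-isopropenyl, 5-OH all trans) | C/C=C(\C)C(=O)OCC1=C[C@@H](O)[C@H](C(C)=C)[C@@H](OC(C)=O)C1=O | intermediate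
14 | tiglic acid, (E)-2-methylbut-2-enoic acid | C/C=C(\C)C(=O)O | starting material
15 | alkoxytriphenylphosphonium tiglate of 13 (formed in the flask) | C/C=C(\C)C(=O)OCC1=C[C@@H](O[P+](c2ccccc2)(c2ccccc2)c2ccccc2)[C@H](C(C)=C)[C@@H](OC(C)=O)C1=O.C/C=C(\C)C(=O)[O-] | intermediate
16 | [(3S,4S,5R)-5-acetoxy-3-[(E)-2-methylbut-2-enoyloxy]-6-oxo-4-(prop-1-en-2-yl)cyclohex-1-en-1-yl]methyl (E)-2-methylbut-2-enoate | C/C=C(\C)C(=O)OCC1=C[C@H](OC(=O)/C(C)=C/C)[C@H](C(C)=C)[C@@H](OC(C)=O)C1=O | intermediate
17 | [(3S,4S,5R)-5-acetoxy-3-[(E)-2-methylbut-2-enoyloxy]-6-oxo-4-(propan-2-yl)cyclohex-1-en-1-yl]methyl (E)-2-methylbut-2-enoate | C/C=C(\C)C(=O)OCC1=C[C@H](OC(=O)/C(C)=C/C)[C@H](C(C)C)[C@@H](OC(C)=O)C1=O | target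

**Step count and risks**
Total steps: 7. Longest linear sequence: 7 steps (1 → 17); 5, 7 and 14 are bought.

The three steps most likely to fail are steps 5, 6 and 3.

Step 5 is the least precedented. The Z-oxoenal may isomerise to the E-isomer, which cannot close. The ring closure may give the 4,5-cis alcohol instead. The γ-hydroxy enone may lose water and aromatise. The fallback sets out from 11 and comes back to the route at 17. Compound 11 is treated with TiCl4 (1.1 equiv, CH2Cl2, −78 °C) so that the bond forms by a stepwise Prins cyclisation and the tertiary cation is captured by chloride, giving [(3R,4S,5R)-5-acetoxy-4-(2-chloropropan-2-yl)-3-hydroxy-6-oxocyclohex-1-en-1-yl]methyl (E)-2-methylbut-2-enoate F4. Radical dechlorination (Bu3SnH, AIBN, toluene, 80 °C) then gives the isopropyl alcohol [(3R,4S,5R)-5-acetoxy-3-hydroxy-6-oxo-4-(propan-2-yl)cyclohex-1-en-1-yl]methyl (E)-2-methylbut-2-enoate F5, so no hydrogenation is needed. Mitsunobu esterification of F5 with 14 (PPh3, DIAD, toluene) gives 17 directly.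

Step 6 asks a weak acid (tiglic acid) to displace a hindered oxyphosphonium next to a branched carbon, so elimination or no reaction are possible. The fallback sets out from 13 and comes back at 16. Mitsunobu reaction of 13 with the much more acidic chloroacetic acid (PPh3, DIAD, toluene, 0 °C) gives the inverted ester [(3S,4S,5R)-5-acetoxy-3-(2-chloroacetoxy)-6-oxo-4-(prop-1-en-2-yl)cyclohex-1-en-1-yl]methyl (E)-2-methylbut-2-enoate F6. Selective removal of the chloroacetate with thiourea/NaHCO3 (EtOH/THF, 40 °C; acetate and tiglate survive) gives the cis alcohol [(3S,4S,5R)-5-acetoxy-3-hydroxy-6-oxo-4-(prop-1-en-2-yl)cyclohex-1-en-1-yl]methyl (E)-2-methylbut-2-enoate F7. Acylation with retention using 5 (pyridine, DMAP, CH2Cl2) gives 16.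

Step 3 may give low ee or the wrong facial sense on this new hetaryl aldehyde, and acetate 10 ionises easily. The fallback sets out from 6 and comes back at 10. Uncatalysed addition of 7 to 6 (THF, −78 °C) gives the racemic alcohol [2-(1-hydroxy-3-methylbut-2-en-1-yl)furan-3-yl]methyl (E)-2-methylbut-2-enoate F1. MnO2 (CH2Cl2, rt) gives the ketone [2-(3-methylbut-2-enoyl)furan-3-yl]methyl (E)-2-methylbut-2-enoate F2. Asymmetric transfer hydrogenation with RuCl(p-cymene)[(R,R)-TsDPEN] in HCO2H/Et3N (the furyl ring takes the aryl role in the CH/π-controlled transition state; the hindered β,β-dimethyl enone resists 1,4-reduction) gives [2-[(1R)-1-hydroxy-3-methylbut-2-en-1-yl]furan-3-yl]methyl (E)-2-methylbut-2-enoate F3. Acetylation (Ac2O, Et3N, DMAP, 0 °C) gives 10.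

**Further compounds**
F1 | step 3 | rac-[2-(1-hydroxy-3-methylbut-2-en-1-yl)furan-3-yl]methyl (E)-2-methylbut-2-enoate | C/C=C(\C)C(=O)OCc1ccoc1C(O)C=C(C)C
F2 | step 3 | [2-(3-methylbut-2-enoyl)furan-3-yl]methyl (E)-2-methylbut-2-enoate | C/C=C(\C)C(=O)OCc1ccoc1C(=O)C=C(C)C
F3 | step 3 | [2-[(1R)-1-hydroxy-3-methylbut-2-en-1-yl]furan-3-yl]methyl (E)-2-methylbut-2-enoate | C/C=C(\C)C(=O)OCc1ccoc1[C@H](O)C=C(C)C
F4 | step 5 | [(3R,4S,5R)-5-acetoxy-4-(2-chloropropan-2-yl)-3-hydroxy-6-oxocyclohex-1-en-1-yl]methyl (E)-2-methylbut-2-enoate | C/C=C(\C)C(=O)OCC1=C[C@@H](O)[C@H](C(C)(C)Cl)[C@@H](OC(C)=O)C1=O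
F5 | step 5 | [(3R,4S,5R)-5-acetoxy-3-hydroxy-6-oxo-4-(propan-2-yl)cyclohex-1-en-1-yl]methyl (E)-2-methylbut-2-enoate | C/C=C(\C)C(=O)OCC1=C[C@@H](O)[C@H](C(C)C)[C@@H](OC(C)=O)C1=O
F6 | step 6 | [(3S,4S,5R)-5-acetoxy-3-(2-chloroacetoxy)-6-oxo-4-(prop-1-en-2-yl)cyclohex-1-en-1-yl]methyl (E)-2-methylbut-2-enoate | C/C=C(\C)C(=O)OCC1=C[C@H](OC(=O)CCl)[C@H](C(C)=C)[C@@H](OC(C)=O)C1=O
F7 | step 6 | [(3S,4S,5R)-5-acetoxy-3-hydroxy-6-oxo-4-(prop-1-en-2-yl)cyclohex-1-en-1-yl]methyl (E)-2-methylbut-2-enoate | C/C=C(\C)C(=O)OCC1=C[C@H](O)[C@H](C(C)=C)[C@@H](OC(C)=O)C1=O
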